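**Plan**

- Retrosynthesis: the five MOM ethers are cut first, then the Cα–O7 and Cα–OH bonds of the hemiketal (back to the CH2 of a 4-hydroxybenzyl group), then C2–Cα (enolate benzylation), then C2–C8 (ketone α-arylation).
- Enabling feature: Cα is benzylic to the 4-hydroxyphenyl ring (para-OH), sits on the quaternary spiro carbon C2, and carries two oxygens (O7 and OH) inside the five-membered ring O7–C7–C8–C2–Cα. This is the pattern left by two successive quinone methide oxidations of one CH2.
- Forward: the kaempferol and coumaranone ring systems are bought intact and protected, joined C8–C2 by Pd catalysis, and the 4-oxybenzyl arm is added at C2. The spiro dihydrofuran ring then closes oxidatively, and deprotection follows.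
- Stereochemistry: C2 comes from a cinchona phase-transfer benzylation. Cα settles by hemiketal equilibration under the bias of C2.

Key step: step 10

**Remarks on the chemistry**

- Locants: C2/C3/O1 are coumaranone atoms, C7/O7/C8 are kaempferol atoms, and Cα is the benzylic carbon that becomes the hemiketal carbon. By CIP analysis of the target SMILES the target is (2S,αR), with the hemiketal OH syn to the C3 carbonyl.
- Assumption: the natural configuration at Cα is the thermodynamically preferred epimer, since a hemiketal can open and reclose.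
- Kaempferol, 4,6-dihydroxybenzofuran-3(2H)-one and 4-(benzyloxy)benzyl bromide are taken as commercial.
- MOM = methoxymethyl.

**Route**

Step 1
Reactants: 1 kaempferol
Product: 2 kaempferol 3,5,7,4'-tetraacetate
Conditions: Ac2O, pyridine, cat. DMAP, rt to 50 °C
Reagents that add atoms: acetic anhydride, CC(=O)OC(C)=O
Why: Exhaustive phenol acetylation (nucleophilic acyl substitution) should proceed cleanly, DMAP and mild warming bringing in the chelated 5-OH.

Step 2
Reactants: 2 kaempferol 3,5,7,4'-tetraacetate
Product: 3 7-O-benzylkaempferol 3,5,4'-triacetate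
Conditions: BnCl, K2CO3, cat. KI, acetone, reflux
Reagents that add atoms: benzyl chloride, ClCc1ccccc1
Why: Jurd-type selective alkylation of a flavonol peracetate, in which the 7-acetate (its phenoxide being the best leaving group, para to the C4 carbonyl) is cleaved by carbonate and the 7-phenoxide is benzylated in situ (Williamson etherification).

Step 3
Reactants: 3 7-O-benzylkaempferol 3,5,4'-triacetate
Product: 4 7-O-benzylkaempferol
Conditions: K2CO3, MeOH/THF, rt, Ar; then dilute HCl work-up
Reagents that add atoms: none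
Why: Base-mediated methanolysis (transesterification) of aryl acetates should leave the benzyl ether and the pyrone ring untouched at room temperature under argon.

Step 4
Reactants: 4 7-O-benzylkaempferol
Product: 5 7-O-benzyl-3,5,4'-tris-O-(methoxymethyl)kaempferol
Conditions: NaH (excess), MOMCl, DMF, 0 °C to rt
Reagents that add atoms: chloromethyl methyl ether, COCCl
Why: Williamson-type acetal ether formation, with full deprotonation by NaH needed to alkylate the hydrogen-bonded 5-OH as well as the 3- and 4'-OH.

Step 5
Reactants: 5 7-O-benzyl-3,5,4'-tris-O-(methoxymethyl)kaempferol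
Product: 6 7-O-benzyl-8-iodo-3,5,4'-tris-O-(methoxymethyl)kaempferol
Conditions: NIS (1.1 equiv), DMF, 40 °C, dark, no acid additive
Reagents that add atoms: N-iodosuccinimide, O=C1CCC(=O)N1I
Why: Electrophilic aromatic iodination of a 5,7-dialkoxyflavone, which is directed to C8 once the 5-oxygen is alkylated (a free 5-OH would steer to C6), under neutral conditions that spare the MOM groups.

Step 6
Reactants: 7 4,6-dihydroxybenzofuran-3(2H)-one
Product: 8 4,6-bis(methoxymethoxy)benzofuran-3(2H)-one
Conditions: MOMCl, i-Pr2NEt, CH2Cl2, 0 °C to rt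
Reagents that add atoms: chloromethyl methyl ether, COCCl
Why: MOM ether formation on both phenols with a hard electrophile and a mild amine base, conditions under which C2 and enol-oxygen alkylation should not compete.

Step 7
Reactants: 6 7-O-benzyl-8-iodo-3,5,4'-tris-O-(methoxymethyl)kaempferol; 8 4,6-bis(methoxymethoxy)benzofuran-3(2H)-one (1.5 equiv)
Product: 9 2-[7-benzyloxy-3,5-bis(MOM-oxy)-2-(4-MOM-oxyphenyl)-4-oxochromen-8-yl]-4,6-bis(MOM-oxy)benzofuran-3(2H)-one (racemic, enolisable at C2)
Conditions: Pd2(dba)3 (2.5 mol%), XPhos (6 mol%), K3PO4, toluene, 90 °C, Ar; product handled under Ar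
Reagents that add atoms: none
Why: Buchwald–Hartwig-type Pd-catalysed ketone α-arylation, where the acidic coumaranone allows the weak base K3PO4 (tolerated by the flavone), the bulky biarylphosphine should drive reductive elimination of the di-ortho-substituted aryl, and that same hindrance blocks a second arylation.

Step 8
Reactants: 9 the 2-(flavonol-8-yl)coumaranone; 10 4-(benzyloxy)benzyl bromide
Product: 11 (S)-2-[4-(benzyloxy)benzyl]-2-[7-benzyloxy-3,5-bis(MOM-oxy)-2-(4-MOM-oxyphenyl)-4-oxochromen-8-yl]-4,6-bis(MOM-oxy)benzofuran-3(2H)-one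
Conditions: N-[4-(trifluoromethyl)benzyl]cinchoninium bromide (10 mol%), 50% aq. KOH, toluene, 0 °C, degassed, Ar
Reagents that add atoms: none
Why: Asymmetric phase-transfer alkylation of an α-aryl cyclic aryl ketone enolate, the chiral ammonium ion pair shielding one enolate face so that C-benzylation sets the quaternary C2; by analogy with 2-aryl-1-indanone alkylations the cinchoninium series should give the (S) centre, and the pseudoenantiomeric cinchonidinium salt is the switch should the facial sense prove opposite.

Step 9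
Reactants: 11 the (S)-bis-benzyl ether
Product: 12 (S)-2-(4-hydroxybenzyl)-2-[7-hydroxy-3,5-bis(MOM-oxy)-2-(4-MOM-oxyphenyl)-4-oxochromen-8-yl]-4,6-bis(MOM-oxy)benzofuran-3(2H)-one
Conditions: H2 (1 atm), 10% Pd/C, EtOAc/THF, rt
Reagents that add atoms: none
Why: Catalytic hydrogenolysis of the two aryl benzyl ethers should free O7–H and the para-phenol of the benzyl arm, while MOM ethers, the flavone double bond and the quaternary C2–O1 bond are inert under these mild conditions.

Step 10
Reactants: 12 the (S)-4-hydroxybenzyl diphenol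
Product: 16 penta-O-MOM spiro hemiketal (2S,αR), via first para-quinone methide 13 (not isolated), via spiro dihydrofuran 14 (not isolated), via alkoxy quinone methide 15 (not isolated)
Conditions: DDQ (2.3 equiv), 1,4-dioxane/pH 7 aq. phosphate buffer (10:1), rt
Reagents that add atoms: water, O
Why: DDQ should abstract hydride from the phenol-activated CH2 of 12 to give para-quinone methide 13, whose exocyclic carbon is captured 1,6 by O7–H in a 5-exo-trig closure of the ring O7–C7–C8–C2–Cα, giving 14. The Cα–H of 14 is still para to the free phenol and now α to oxygen, so a second equivalent of DDQ should take it to the alkoxy quinone methide 15 (an oxocarbenium in its other resonance form), which water captures at Cα to give hemiketal 16. The reaction type is the DDQ oxidation of 4-alkylphenols through quinone methides to the carbonyl oxidation level, combined with the intramolecular phenol capture used in oxidative closures to flavans and 2-aryl-2,3-dihydrobenzofurans. Site selectivity rests on there being one free 4-hydroxybenzyl group, every other phenol being a MOM ether without an activated benzylic hydrogen, and on C2 being quaternary, so that neither quinone methide can tautomerise to a styrene or aromatise to a benzofuran; a quinone methide caught by water instead of O7 is oxidised on to the 4-hydroxyphenyl ketone, which closes to the same hemiketal. The Cα stereocentre is under thermodynamic control through ring–chain tautomerism (hemiketal to hydroxy ketone and back) and should settle, under the bias of the fixed C2 centre, on the epimer with OH syn to the C3 carbonyl (hydrogen bond) and the aryl group syn to O1.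

Step 11
Reactants: 16 penta-O-MOM spiro hemiketal (2S,αR)
Product: 17 CNP0283000.1 (target, 2S,αR)
Conditions: conc. HCl (few equiv), i-PrOH/THF/H2O, 45 °C; aqueous work-up
Reagents that add atoms: none
Why: Acid-catalysed hydrolysis of the five MOM acetals, routine for polyphenolic flavonoids, cannot touch the quaternary C2, and the hemiketal, if it ionises or opens in acid, recloses from water to the same thermodynamic Cα epimer.

**Compound list**

1 | kaempferol | O=c1c(O)c(-c2ccc(O)cc2)oc2cc(O)cc(O)c12 | starting material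
2 | kaempferol 3,5,7,4'-tetraacetate | O=c1c(OC(C)=O)c(-c2ccc(OC(C)=O)cc2)oc2cc(OC(C)=O)cc(OC(C)=O)c12 | intermediate
3 | 7-O-benzylkaempferol 3,5,4'-triacetate | O=c1c(OC(C)=O)c(-c2ccc(OC(C)=O)cc2)oc2cc(OCc3ccccc3)cc(OC(C)=O)c12 | intermediate
4 | 7-O-benzylkaempferol | O=c1c(O)c(-c2ccc(O)cc2)oc2cc(OCc3ccccc3)cc(O)c12 | intermediate
5 | 7-O-benzyl-3,5,4'-tris-O-(methoxymethyl)kaempferol | O=c1c(OCOC)c(-c2ccc(OCOC)cc2)oc2cc(OCc3ccccc3)cc(OCOC)c12 | intermediate
6 | 7-O-benzyl-8-iodo-3,5,4'-tris-O-(methoxymethyl)kaempferol | O=c1c(OCOC)c(-c2ccc(OCOC)cc2)oc2c(I)c(OCc3ccccc3)cc(OCOC)c12 | intermediate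
7 | 4,6-dihydroxybenzofuran-3(2H)-one | O=C1COc2cc(O)cc(O)c12 | starting material
8 | 4,6-bis(methoxymethoxy)benzofuran-3(2H)-one | O=C1COc2cc(OCOC)cc(OCOC)c12 | intermediate
9 | 2-(protected flavonol-8-yl)-4,6-bis(MOM-oxy)benzofuran-3(2H)-one, racemic | O=C1C(c2c(OCc3ccccc3)cc(OCOC)c3c(=O)c(OCOC)c(-c4ccc(OCOC)cc4)oc23)Oc2cc(OCOC)cc(OCOC)c12 | intermediate
10 | 4-(benzyloxy)benzyl bromide | BrCc1ccc(OCc2ccccc2)cc1 | starting material
11 | (S)-2-[4-(benzyloxy)benzyl]-2-(7-O-benzyl flavonol-8-yl) coumaranone, penta-MOM | O=C1c2c(OCOC)cc(OCOC)cc2O[C@@]1(Cc1ccc(OCc3ccccc3)cc1)c1c(OCc3ccccc3)cc(OCOC)c3c(=O)c(OCOC)c(-c4ccc(OCOC)cc4)oc13 | intermediate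
12 | (S)-2-(4-hydroxybenzyl)-2-(7-hydroxy flavonol-8-yl) coumaranone, penta-MOM (key-step precursor) | O=C1c2c(OCOC)cc(OCOC)cc2O[C@@]1(Cc1ccc(O)cc1)c1c(O)cc(OCOC)c2c(=O)c(OCOC)c(-c3ccc(OCOC)cc3)oc12 | intermediate
13 | first para-quinone methide (Cα=C exocyclic, O7–H free) | O=C1c2c(OCOC)cc(OCOC)cc2O[C@@]1(C=C1C=CC(=O)C=C1)c1c(O)cc(OCOC)c2c(=O)c(OCOC)c(-c3ccc(OCOC)cc3)oc12 | intermediate
14 | spiro dihydrofuran with Cα–H (Cα epimers), penta-MOM | O=C1c2c(OCOC)cc(OCOC)cc2O[C@@]12c1c(cc(OCOC)c3c(=O)c(OCOC)c(-c4ccc(OCOC)cc4)oc13)OC2c1ccc(O)cc1 | intermediate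
15 | alkoxy para-quinone methide (Cα exocyclic to the quinoid ring, O7 on Cα) | O=C1c2c(OCOC)cc(OCOC)cc2O[C@@]12c1c(cc(OCOC)c3c(=O)c(OCOC)c(-c4ccc(OCOC)cc4)oc13)OC2=C1C=CC(=O)C=C1 | intermediate
16 | penta-O-MOM spiro hemiketal (2S,αR), free 4-hydroxyphenyl (key-step product) | O=C1c2c(OCOC)cc(OCOC)cc2O[C@@]12c1c(cc(OCOC)c3c(=O)c(OCOC)c(-c4ccc(OCOC)cc4)oc13)O[C@]2(O)c1ccc(O)cc1 | intermediate
17 | CNP0283000.1 (2S,αR) | O=C1c2c(O)cc(O)cc2O[C@@]12c1c(cc(O)c3c(=O)c(O)c(-c4ccc(O)cc4)oc13)O[C@]2(O)c1ccc(O)cc1 | target

**Step count**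

Total: 11 steps. Longest linear sequence: 10 steps (steps 1–5, then 7–11); the coumaranone branch (step 6) joins at step 7.

**Steps most likely to fail, with fallbacks**

1. Step 10. The sequence may stall after the first oxidation, because hydride abstraction from the α-aryloxy Cα–H next to the carbonyl-bearing quaternary C2 is slower than the first. The hydroquinone by-product may also cleave the acid-labile 5-MOM ether. Fallback: bring Cα in at the ketone oxidation level. Setting out from 9, O-acylation with 4-(benzyloxy)benzoyl chloride and Et3N in CH2Cl2 should give the enol ester 3-[4-(benzyloxy)benzoyloxy]-2-(flavonol-8-yl)benzofuran F1. A chiral nucleophilic acyl-transfer catalyst (planar-chiral 4-aminopyridine or an isothiourea; Steglich/Black-type O-to-C rearrangement) should then move the aroyl group to C2 and give the (R)-2-aroyl-2-aryl coumaranone F2. If the enantioselectivity of the transfer is insufficient, F2 is resolved on a chiral stationary phase. Hydrogenolysis (H2, Pd/C) of both benzyl ethers of F2 frees O7–H, which adds to the aroyl ketone, and the route is rejoined at 16.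

2. Step 7. Reductive elimination from the hindered arylpalladium enolate may be slow, giving proto-deiodination of 6, and the product enolate may autoxidise at C2. Fallback: replace enolate arylation by an sp2–sp2 cross-coupling. Setting out from 8, TBSOTf/Et3N should give the silyl enol ether 3-(tert-butyldimethylsilyloxy)-4,6-bis(MOM-oxy)benzofuran F3. Zincation at C2 with TMPZnCl·LiCl gives the benzofuran-2-ylzinc chloride F4 (used in situ). Negishi coupling of F4 with 6 (Pd/SPhos, THF, 50 °C) gives the 2-aryl-3-silyloxybenzofuran F5. Buffered desilylation (TBAF/AcOH, THF, 0 °C) unveils the ketone and rejoins the route at 9.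

3. Step 8. Facial discrimination may be poor, because the di-ortho-substituted aryl group is twisted out of the enolate plane and may not fit the ion-pair model, and some O-benzylation may occur. Fallback: give up asymmetric catalysis for resolution. Setting out from 9, benzylation with 10 under achiral phase transfer (Bu4NBr, K2CO3, toluene) gives racemic 11 F6. Preparative chromatography of F6 on a polysaccharide chiral stationary phase delivers the (S)-enantiomer, which is 11. The absolute configuration is to be secured by X-ray or ECD at 11 or 16.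

**Further compounds**

F1 | step 10 | 3-[4-(benzyloxy)benzoyloxy]-2-(protected flavonol-8-yl)-4,6-bis(MOM-oxy)benzofuran | O=C(Oc1c(-c2c(OCc3ccccc3)cc(OCOC)c3c(=O)c(OCOC)c(-c4ccc(OCOC)cc4)oc23)oc2cc(OCOC)cc(OCOC)c12)c1ccc(OCc2ccccc2)cc1
F2 | step 10 | (R)-2-[4-(benzyloxy)benzoyl]-2-(7-O-benzyl flavonol-8-yl)-4,6-bis(MOM-oxy)benzofuran-3(2H)-one | O=C1c2c(OCOC)cc(OCOC)cc2O[C@@]1(C(=O)c1ccc(OCc3ccccc3)cc1)c1c(OCc3ccccc3)cc(OCOC)c3c(=O)c(OCOC)c(-c4ccc(OCOC)cc4)oc13
F3 | step 7 | 3-(tert-butyldimethylsilyloxy)-4,6-bis(methoxymethoxy)benzofuran | CC(C)(C)[Si](C)(C)Oc1coc2cc(OCOC)cc(OCOC)c12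
F4 | step 7 | [3-(tert-butyldimethylsilyloxy)-4,6-bis(methoxymethoxy)benzofuran-2-yl]zinc chloride | Cl[Zn]c1oc2cc(OCOC)cc(OCOC)c2c1O[Si](C)(C)C(C)(C)C
F5 | step 7 | 3-(tert-butyldimethylsilyloxy)-2-(protected flavonol-8-yl)-4,6-bis(methoxymethoxy)benzofuran | CC(C)(C)[Si](C)(C)Oc1c(-c2c(OCc3ccccc3)cc(OCOC)c3c(=O)c(OCOC)c(-c4ccc(OCOC)cc4)oc23)oc2cc(OCOC)cc(OCOC)c12
F6 | step 8 | racemic 2-[4-(benzyloxy)benzyl]-2-(7-O-benzyl flavonol-8-yl)-4,6-bis(MOM-oxy)benzofuran-3(2H)-one | O=C1c2c(OCOC)cc(OCOC)cc2OC1(Cc1ccc(OCc3ccccc3)cc1)c1c(OCc3ccccc3)cc(OCOC)c3c(=O)c(OCOC)c(-c4ccc(OCOC)cc4)oc13
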